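The earlier runs and the new flask are simulated with constants of no real substance, and the scatter is random.

The easy step comes first: ash has the charges of the midnight run, so I read it there, 32.9% at 2.50 d. That run also shows how fast the product comes. Its rise slows by a factor 1.52 from the interval ending at 1.04 d to the one ending at 2.50 d. I take this as the pseudo-first-order conversion of mono adduct into bis adduct, which gives 2.40 d: the ripening time, in which the rise falls by a factor e. It is a reading, and loose by the scatter.

| flask | substrate | partner | remark | time |
|---|---|---|---|---|
| midnight | 13 mM | 19.5 mM | run made earlier |  |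
| dusk | 18 mM | 19.5 mM | run made earlier |  |
| noon | 29 mM | 19.5 mM | run made earlier |  |
| oak | 13 mM (fed, over 50 h) | 19.5 mM | all else is in the flask from the start; the feed brings no volume worth counting | 2.5 d |
| cedar | 13 mM | 19.5 mM (fed, over 50 h) | all else is in the flask from the start; the feed brings no volume worth counting | 2.5 d |
| ash | 13 mM | 19.5 mM | everything together at the start | 2.5 d |

| run | time / d | bis adduct / % |
|---|---|---|
| midnight | 0.208 | 2.1 |
| midnight | 0.500 | 8.7 |
| midnight | 1.04 | 17.4 |
| midnight | 2.50 | 32.9 |
| dusk | 0.250 | 3.9 |
| dusk | 0.500 | 5.9 |
| dusk | 1.25 | 18.1 |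
| dusk | 3.00 | 27.8 |
| noon | 0.250 | 3.2 |
| noon | 0.500 | 4.0 |
| noon | 1.25 | 10.7 |
| noon | 3.00 | 14.4 |

(readings scatter by 1 percentage point)



- the flask that comes out highest in amount of bis adduct, in percent of the substrate charged, or "all alike" when all lie within 1.5 percentage points (oak / cedar / ash / all alike)
- bis adduct at the end, in percent of the substrate charged, oak
- bis adduct at the end, in percent of the substrate charged, cedar
- bis adduct at the end, in percent of the substrate charged, ash

Now the settings. Feeding substrate over 50 h brings each portion in, on average, 1.04 d late. That lag is shorter than the ripening time, so I use the last slope of the midnight run and get 21.8% for oak. Feeding partner has the same lag, so my reckoning gives cedar that figure too and cannot part the two. Either way, ash stays higher.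

The forecast names ash, with 33.5% for ash, 20% for oak and 17% for cedar, both feeds below my figure. Its ground: “Both feeds delay mono build-up, so ash wins”.

The flasks give 32.7% for ash, 22.6% for oak and 20.0% for cedar, so ash is highest. Side product A stands close together at the end: 47.6% in ash, 50.7% in oak, 49.8% in cedar. In ash, substrate is down to 0.191% at 1.25 d, with 30.3% mono adduct; the ripening time turns that into 18.0% at 2.5 d, and the flask holds 18.6%.

    substrate + partner → mono adduct + released group (k = 6.20 L mol⁻¹ h⁻¹)
    partner + mono adduct → bis adduct + released group (k = 1.80 L mol⁻¹ h⁻¹)
    substrate + released group → side product A (k = 55.0 L mol⁻¹ h⁻¹)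
    substrate + bis adduct → side product B (k = 2.70 L mol⁻¹ h⁻¹)

Cedar read later, at 6.0 d: from its 20.0% bis adduct and 27.9% mono adduct at 2.50 d, the ripening time gives an estimate of 41.4% bis adduct. The flask gives 40.5%.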